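**Retrosynthetic overview**

- The free acid is unmasked last from a tert-butyl ester. The side-chain ester C–O bond is never made from a preformed dienoic acid: the lactone alcohol carries only an acrylate.
- The dienoate C2'=C3' bond is cut by cross-metathesis (CM) between that acrylate and the vinyl terminus of a 2-methyl-1,3-diene side chain.
- The lactone core comes from the mono-acrylate of C2-symmetric (3S,4S)-hexa-1,5-diene-3,4-diol by hydroxyl-directed, ring-size-selective ring-closing metathesis (RCM), followed in the same flask by CM with tert-butyl acrylate. Both ring stereocenters come from the diol.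
- The side chain comes from (R)-β-citronellene (C6' methyl center) and (S)-propylene oxide (C11' carbinol); CM with methacrolein sets the E-trisubstituted alkene, and methylenation gives the diene.
- Ring order: there is one ring, the 5,6-dihydro-2H-pyran-2-one, closed by RCM in step 2.

Assumption: the three chiral-pool starting materials are bought as single enantiomers.

**Route**

Step 1
Reactants: 1 (3S,4S)-hexa-1,5-diene-3,4-diol
Product: 2 (3S,4S)-4-hydroxyhexa-1,5-dien-3-yl prop-2-enoate
Conditions: acryloyl chloride (1.0 equiv), 2,4,6-collidine, CH2Cl2, −78 → −30 °C; 1 used in 1.5-fold excess and the surplus recovered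
Reagents that add atoms: acryloyl chloride, C=CC(Cl)=O
Why: Acylation of an alcohol with an acid chloride; the two hydroxyls of C2-symmetric 1 are homotopic, so the mono-ester is one compound whichever oxygen reacts, and no stereocenter is touched.

Step 2
Reactants: 2 (3S,4S)-4-hydroxyhexa-1,5-dien-3-yl prop-2-enoate
Product: 4 tert-butyl (2E)-3-[(2S,3S)-3-hydroxy-6-oxo-3,6-dihydro-2H-pyran-2-yl]prop-2-enoate, via hydroxy vinyl lactone 3 (not isolated)
Conditions: RuCl2(H2IMes)(=CH-C6H4-2-OiPr) (second-generation Hoveyda–Grubbs catalyst, 5 mol %), 1,4-benzoquinone (10 mol %), CH2Cl2 (0.02 M), 40 °C, 3 h; then tert-butyl acrylate (10 equiv), further 5 mol % catalyst, 40 °C, 16 h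
Reagents that add atoms: tert-butyl acrylate, C=CC(=O)OC(C)(C)C
Why: Tandem ring-closing metathesis/cross-metathesis, in which the ruthenium carbene loads on the vinyl group beside the free allylic hydroxyl (hydroxyl-accelerated, while the acyloxy-bearing vinyl is deactivated) and can reach the acrylate from there only through the six-membered ring, giving the Z-enoate lactone 3 with both stereocenters of 1 intact, after which the surviving vinyl group undergoes E-selective CM with the acrylate partner.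

Step 3
Reactants: 4 tert-butyl (2E)-3-[(2S,3S)-3-hydroxy-6-oxo-3,6-dihydro-2H-pyran-2-yl]prop-2-enoate
Product: 5 tert-butyl (2E)-3-[(2S,3S)-6-oxo-3-(prop-2-enoyloxy)-3,6-dihydro-2H-pyran-2-yl]prop-2-enoate
Conditions: acryloyl chloride, iPr2NEt, CH2Cl2, −40 → 0 °C
Reagents that add atoms: acryloyl chloride, C=CC(Cl)=O
Why: O-Acylation with an acid chloride and a hindered amine at low temperature, which avoids translactonisation and β-elimination of the base-sensitive lactone and leaves both ring stereocenters untouched.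

Step 4
Reactants: 6 (R)-3,7-dimethylocta-1,6-diene [(R)-β-citronellene]
Product: 8 (R)-4-methylhex-5-en-1-ol, via (R)-4-methylhex-5-enal 7 (not isolated)
Conditions: O3 (1.0 equiv, Sudan Red 7B end point), CH2Cl2/MeOH 4:1, −78 °C; then NaBH4 (excess), −78 → 20 °C
Reagents that add atoms: ozone, O=[O+][O-]
Why: Chemoselective ozonolysis of the electron-rich trisubstituted alkene (the monosubstituted vinyl group reacts far more slowly) with reductive NaBH4 work-up; the methyl-bearing stereocenter is remote from the cleaved bond and is carried over unchanged.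

Step 5
Reactants: 8 (R)-4-methylhex-5-en-1-ol
Product: 9 (R)-6-bromo-3-methylhex-1-ene
Conditions: CBr4, PPh3, CH2Cl2, 0 °C
Reagents that add atoms: carbon tetrabromide, BrC(Br)(Br)Br
Why: Appel bromination of a primary alcohol under neutral conditions; the stereocenter is not involved.

Step 6
Reactants: 9 (R)-6-bromo-3-methylhex-1-ene; 10 (S)-2-methyloxirane [(S)-propylene oxide]
Product: 12 (2S,7R)-7-methylnon-8-en-2-ol, via Grignard reagent 11 (not isolated)
Conditions: Mg, THF, 20–40 °C; then CuI (10 mol %), 10, −30 → 0 °C; H2O quench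
Reagents that add atoms: none
Why: Grignard formation followed by copper-catalysed SN2 opening of the epoxide at its unsubstituted carbon, so the (S) carbinol center of 10 is retained as C2 of 12 and the (R) methyl center comes from 6.

Step 7
Reactants: 12 (2S,7R)-7-methylnon-8-en-2-ol
Product: 13 (2E,4R,9S)-9-hydroxy-2,4-dimethyldec-2-enal
Conditions: methacrolein (10 equiv), RuCl2(H2IMes)(=CH-C6H4-2-OiPr) (second-generation Hoveyda–Grubbs catalyst, 5 mol %), CH2Cl2, 40 °C, 24 h
Reagents that add atoms: methacrolein, CC(=C)C=O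
Why: Cross-metathesis of a terminal alkene with a 1,1-disubstituted enal, which gives the thermodynamically favoured (E)-2-methyl-2-enal; the remote free hydroxyl is tolerated and the allylic stereocenter is not touched.

Step 8
Reactants: 13 (2E,4R,9S)-9-hydroxy-2,4-dimethyldec-2-enal
Product: 14 (2S,7R,8E)-7,9-dimethylundeca-8,10-dien-2-ol
Conditions: Ph3PCH3Br (2.5 equiv), KOtBu (2.4 equiv), THF, 0 °C; then 13, −78 → 0 °C
Reagents that add atoms: methyltriphenylphosphonium bromide, C[P+](c1ccccc1)(c1ccccc1)c1ccccc1.[Br-]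
Why: Wittig methylenation, in which the non-stabilised ylide adds to the aldehyde much faster than it deprotonates the γ-position, so the allylic stereocenter and the E-alkene are preserved (one equivalent of ylide is spent on the hydroxyl).

Step 9
Reactants: 5 tert-butyl (2E)-3-[(2S,3S)-6-oxo-3-(prop-2-enoyloxy)-3,6-dihydro-2H-pyran-2-yl]prop-2-enoate; 14 (2S,7R,8E)-7,9-dimethylundeca-8,10-dien-2-ol
Product: 15 (2S,3S)-2-[(1E)-3-tert-butoxy-3-oxoprop-1-en-1-yl]-6-oxo-3,6-dihydro-2H-pyran-3-yl (2E,4E,6R,11S)-11-hydroxy-4,6-dimethyldodeca-2,4-dienoate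
Conditions: 5 (1.5 equiv), RuCl2(H2IMes)(=CH-C6H4-2-OiPr) (second-generation Hoveyda–Grubbs catalyst, 10 mol % in two portions), CH2Cl2 (0.05 M), 40 °C, argon sparge
Reagents that add atoms: none
Why: Cross-metathesis of a 1,3-diene with an electron-poor alkene, in which the terminal vinyl group of 14 is the only accessible alkene of the diene (its neighbour is trisubstituted and flanked by a branched carbon), the acrylate of 5 is the only terminal alkene of the lactone, and acrylate CM gives the E-enoate, so the (2E,4E)-dienoate forms without touching any stereocenter.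

Step 10
Reactants: 15 (2S,3S)-2-[(1E)-3-tert-butoxy-3-oxoprop-1-en-1-yl]-6-oxo-3,6-dihydro-2H-pyran-3-yl (2E,4E,6R,11S)-11-hydroxy-4,6-dimethyldodeca-2,4-dienoate
Product: 16 (2E)-3-[(2S,3S)-3-{[(2E,4E,6R,11S)-11-hydroxy-4,6-dimethyldodeca-2,4-dienoyl]oxy}-6-oxo-3,6-dihydro-2H-pyran-2-yl]prop-2-enoic acid (CNP0107712.2)
Conditions: TFA/CH2Cl2 1:4, 0 → 20 °C, 2 h; evaporate, then brief MeOH/H2O to cleave any trifluoroacetate on the alcohol
Reagents that add atoms: none
Why: Acidolysis of a tert-butyl ester with loss of isobutene, under which the lactone, the other two esters, the dienoate and the secondary alcohol are stable, whereas basic hydrolysis would trigger elimination to the 2-pyranone.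

**Compound list**

1 | (3S,4S)-hexa-1,5-diene-3,4-diol | O[C@H]([C@H](C=C)O)C=C | starting material
2 | (3S,4S)-4-hydroxyhexa-1,5-dien-3-yl prop-2-enoate | O[C@H]([C@H](C=C)OC(=O)C=C)C=C | intermediate
3 | (5S,6S)-6-ethenyl-5-hydroxy-5,6-dihydro-2H-pyran-2-one | O[C@H]1C=CC(=O)O[C@H]1C=C | intermediate
4 | tert-butyl (2E)-3-[(2S,3S)-3-hydroxy-6-oxo-3,6-dihydro-2H-pyran-2-yl]prop-2-enoate | O[C@H]1C=CC(=O)O[C@H]1/C=C/C(=O)OC(C)(C)C | intermediate
5 | tert-butyl (2E)-3-[(2S,3S)-6-oxo-3-(prop-2-enoyloxy)-3,6-dihydro-2H-pyran-2-yl]prop-2-enoate | C=CC(=O)O[C@H]1C=CC(=O)O[C@H]1/C=C/C(=O)OC(C)(C)C | intermediate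
6 | (R)-3,7-dimethylocta-1,6-diene | C=C[C@H](C)CCC=C(C)C | starting material
7 | (R)-4-methylhex-5-enal | C=C[C@H](C)CCC=O | intermediate
8 | (R)-4-methylhex-5-en-1-ol | C=C[C@H](C)CCCO | intermediate
9 | (R)-6-bromo-3-methylhex-1-ene | C=C[C@H](C)CCCBr | intermediate
10 | (S)-2-methyloxirane | C[C@H]1CO1 | starting material
11 | [(4R)-4-methylhex-5-en-1-yl]magnesium bromide | C=C[C@H](C)CCC[Mg]Br | intermediate
12 | (2S,7R)-7-methylnon-8-en-2-ol | C=C[C@H](C)CCCC[C@H](C)O | intermediate
13 | (2E,4R,9S)-9-hydroxy-2,4-dimethyldec-2-enal | CC(/C=O)=C\[C@H](C)CCCC[C@H](C)O | intermediate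
14 | (2S,7R,8E)-7,9-dimethylundeca-8,10-dien-2-ol | CC(/C=C)=C\[C@H](C)CCCC[C@H](C)O | intermediate
15 | (2S,3S)-2-[(1E)-3-tert-butoxy-3-oxoprop-1-en-1-yl]-6-oxo-3,6-dihydro-2H-pyran-3-yl (2E,4E,6R,11S)-11-hydroxy-4,6-dimethyldodeca-2,4-dienoate | CC(/C=C/C(=O)O[C@H]1C=CC(=O)O[C@H]1/C=C/C(=O)OC(C)(C)C)=C\[C@H](C)CCCC[C@H](C)O | intermediate
16 | (2E)-3-[(2S,3S)-3-{[(2E,4E,6R,11S)-11-hydroxy-4,6-dimethyldodeca-2,4-dienoyl]oxy}-6-oxo-3,6-dihydro-2H-pyran-2-yl]prop-2-enoic acid | CC(/C=C/C(=O)O[C@H]1C=CC(=O)O[C@H]1/C=C/C(=O)O)=C\[C@H](C)CCCC[C@H](C)O | target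

**Step count and risks**

Total: 10 steps. Longest linear sequence: 7 steps (steps 4 to 10, from 6).

The three steps most likely to fail are step 2, step 9 and step 7, in that order of concern.

Step 2 (ring size). If the carbene closes onto the acrylate from the acyloxy-bearing vinyl group, the five-membered butenolide forms instead of the dihydropyranone. The fallback sets out from 1 and comes back at 4, and it removes the choice by protecting-group control. Diol 1 is mono-silylated (NaH, TBSCl, THF) to (3S,4S)-4-{[tert-butyl(dimethyl)silyl]oxy}hexa-1,5-dien-3-ol F1. Cross-metathesis with tert-butyl acrylate (same ruthenium catalyst) takes place at the vinyl group beside the free hydroxyl and gives tert-butyl (2E,4S,5S)-5-{[tert-butyl(dimethyl)silyl]oxy}-4-hydroxyhepta-2,6-dienoate F2. Acryloyl chloride and iPr2NEt give tert-butyl (2E,4S,5S)-5-{[tert-butyl(dimethyl)silyl]oxy}-4-(prop-2-enoyloxy)hepta-2,6-dienoate F3. In this triene the only terminal alkene besides the acrylate sits on the silyloxy carbon, so RCM can close only the six-membered ring, giving tert-butyl (2E)-3-[(2S,3S)-3-{[tert-butyl(dimethyl)silyl]oxy}-6-oxo-3,6-dihydro-2H-pyran-2-yl]prop-2-enoate F4. HF·pyridine in THF then gives 4.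

Step 7 (hindered cross-metathesis). The alkene of 12 carries an allylic branch and methacrolein is 1,1-disubstituted, so turnover may be poor. The fallback sets out from 12 and comes back at 13, and it replaces metathesis by carbonyl olefination. Ozonolysis of 12 (O3, CH2Cl2, −78 °C; PPh3) gives (2R,7S)-7-hydroxy-2-methyloctanal F5, which is treated at once with 2-(triphenylphosphoranylidene)propanal in toluene at 80 °C (E-selective Wittig reaction) to give 13.

Step 9 (diene–acrylate cross-metathesis). The conjugated vinyl carbene is sluggish, and cleavage at the internal alkene or diene homodimerisation could lower the yield. The fallback sets out from 4 together with 13 and comes back at 15, so steps 3 and 8 are then not needed; the C2'=C3' bond is made by a Wittig reaction instead. Alcohol 4 is acylated with bromoacetyl bromide and pyridine at −20 °C to tert-butyl (2E)-3-[(2S,3S)-3-[(bromoacetyl)oxy]-6-oxo-3,6-dihydro-2H-pyran-2-yl]prop-2-enoate F6. PPh3 in MeCN gives [2-({(2S,3S)-2-[(1E)-3-tert-butoxy-3-oxoprop-1-en-1-yl]-6-oxo-3,6-dihydro-2H-pyran-3-yl}oxy)-2-oxoethyl](triphenyl)phosphonium bromide F7. Aqueous NaHCO3 gives the stabilised ylide (2S,3S)-2-[(1E)-3-tert-butoxy-3-oxoprop-1-en-1-yl]-6-oxo-3,6-dihydro-2H-pyran-3-yl (triphenyl-λ5-phosphanylidene)acetate F8, which reacts with 13 in toluene at 50 °C to give 15.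

**Further compounds**

F1 | step 2 | (3S,4S)-4-{[tert-butyl(dimethyl)silyl]oxy}hexa-1,5-dien-3-ol | O[C@H]([C@H](C=C)O[Si](C)(C)C(C)(C)C)C=C
F2 | step 2 | tert-butyl (2E,4S,5S)-5-{[tert-butyl(dimethyl)silyl]oxy}-4-hydroxyhepta-2,6-dienoate | O[C@H]([C@H](C=C)O[Si](C)(C)C(C)(C)C)/C=C/C(=O)OC(C)(C)C
F3 | step 2 | tert-butyl (2E,4S,5S)-5-{[tert-butyl(dimethyl)silyl]oxy}-4-(prop-2-enoyloxy)hepta-2,6-dienoate | C=CC(=O)O[C@H]([C@H](C=C)O[Si](C)(C)C(C)(C)C)/C=C/C(=O)OC(C)(C)C
F4 | step 2 | tert-butyl (2E)-3-[(2S,3S)-3-{[tert-butyl(dimethyl)silyl]oxy}-6-oxo-3,6-dihydro-2H-pyran-2-yl]prop-2-enoate | CC(C)(C)[Si](C)(C)O[C@H]1C=CC(=O)O[C@H]1/C=C/C(=O)OC(C)(C)C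
F5 | step 7 | (2R,7S)-7-hydroxy-2-methyloctanal | O=C[C@H](C)CCCC[C@H](C)O
F6 | step 9 | tert-butyl (2E)-3-[(2S,3S)-3-[(bromoacetyl)oxy]-6-oxo-3,6-dihydro-2H-pyran-2-yl]prop-2-enoate | BrCC(=O)O[C@H]1C=CC(=O)O[C@H]1/C=C/C(=O)OC(C)(C)C
F7 | step 9 | [2-({(2S,3S)-2-[(1E)-3-tert-butoxy-3-oxoprop-1-en-1-yl]-6-oxo-3,6-dihydro-2H-pyran-3-yl}oxy)-2-oxoethyl](triphenyl)phosphonium bromide | [Br-].O=C(C[P+](c1ccccc1)(c1ccccc1)c1ccccc1)O[C@H]1C=CC(=O)O[C@H]1/C=C/C(=O)OC(C)(C)C
F8 | step 9 | (2S,3S)-2-[(1E)-3-tert-butoxy-3-oxoprop-1-en-1-yl]-6-oxo-3,6-dihydro-2H-pyran-3-yl (triphenyl-λ5-phosphanylidene)acetate | O=C(C=P(c1ccccc1)(c1ccccc1)c1ccccc1)O[C@H]1C=CC(=O)O[C@H]1/C=C/C(=O)OC(C)(C)C
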